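Readings and results were generated by integration with constants of no real substance, noise included.

- Substrate is what we count in zeta, gamma, theta and beta: the share asked for has as its denominator the substrate that has gone to products.

| flask | substrate | first nucleophile | second nucleophile | remark | time |
|---|---|---|---|---|---|
| violet | 0.50 M | 0.11 M | 0.25 M | run made earlier |  |
| ochre | 0.50 M | 0.54 M | 0.25 M | run made earlier |  |
| teal | 0.50 M | 0.75 M | 0.36 M | run made earlier |  |
| zeta | 0.50 M | 0.750 M | 0.250 M |  | 4.0 h |
| gamma | 0.25 M | 0.750 M | 0.250 M |  | 4.0 h |
| theta | 0.50 M | 0.250 M | 0.250 M |  | 4.0 h |
| beta | 1.0 M | 0.200 M | 1.00 M |  | 4.0 h |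

| run | time / min | target / % | other capture product / % |
|---|---|---|---|
| violet | 15.0 | 0.6 | 1.7 |
| violet | 40.0 | 0.9 | 5.3 |
| violet | 80.0 | 0.9 | 8.9 |
| violet | 120 | 0.4 | 13.6 |
| ochre | 10.0 | 0.4 | 0.8 |
| ochre | 20.0 | 0.5 | 2.3 |
| ochre | 50.0 | 0.9 | 4.9 |
| ochre | 120 | 3.0 | 11.2 |
| teal | 10.0 | 0.6 | 0.7 |
| teal | 20.0 | 0.6 | 2.1 |
| teal | 50.0 | 0.5 | 5.4 |
| teal | 120 | 1.8 | 12.1 |

(readings scatter by 0.5 percentage points)

- the numbers in the tables scatter by 0.5 percentage points (one standard deviation)

- the flasks by share of target in all that became target or other capture product or solvolysis product, highest first, at 4.0 h (zeta / gamma / theta / beta)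
- the share of target in all that became target or other capture product or solvolysis product of the flask you put first, at 4.0 h
- the share of target in all that became target or other capture product or solvolysis product of the flask you put last, at 4.0 h

- At 120 min, target plus other capture product reads 14.0% in violet, 14.2% in ochre and 13.9% in teal, although first nucleophile ran from 0.11 M to 0.75 M.
- We therefore read ionisation as the rate-limiting step, with a mean loss of 14.0% and a first-order constant of 0.0756 /h; first order is our assumption, since each run held 0.50 M of substrate.
- The quantity we carry is the ionisation turnover count, this constant times the time, which is 0.302 at 4.0 h.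
- In the first instants, other capture product at 20.0 min reads 2.3% in ochre and 2.1% in teal, more than target at 0.5% and 0.6%, two readings about the size of the scatter.
- In the middle the split moves in ochre: from 50.0 min to 120 min, the readings give target a quarter of the new product.
- At the end, our count leaves 73.9% of the substrate in each flask and gives a denominator of 26.1%.
- Our own reckoning lets the mean ochre and teal target grow with the square of time, which gives 9.60% and a share of 36.8% for zeta.
- Violet's target scaled the same way gives a share of 6.13%, and we expect beta's share to be lower than that, since its ratio of first to second nucleophile is 0.200, lower than violet's 0.440.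
- The forecast gave zeta > gamma > theta > beta, with 24% (12% to 38%) and 3% (0.5% to 9%), reading “This suggests rate-limiting ionisation, first order in substrate”.
- We keep its order but part on the top share: its about 22% other capture product and about 9% target stand beside our whole 26.1%.

    substrate → intermediate (k = 0.0800 /h)
    first nucleophile + intermediate → target (k = 9.70 /M/h)
    second nucleophile + intermediate → other capture product (k = 140 /M/h)
    intermediate → solvolysis product (k = 0.730 /h)
    second nucleophile → decomposed reagent (k = 0.360 /h)

- Zeta came first at 36.3% and beta last at 3.90%, in the order zeta > gamma > theta > beta. Ionisation ran throughout zeta and left 72.6% of the substrate at 4.00 h, against our 73.9%, while second nucleophile fell to 34.1% of its charge by 2.00 h, with 76% of its decomposition to decomposed reagent up to 4.0 h then behind it, and to 8.98% at 4.00 h, when target stood at 9.76% beside 16.1% other capture product. Zeta left until 15 h kept 30.1% of its substrate, where the same count gives 32.2%, and held 45.5% target.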